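**Plan**
- Cuts: the quinone is masked as its hydroquinone dimethyl ether (released last). The C32 side chain is cut once, at C19–C20: C20 is the sp3 CH2 ending a C16 tail, C19 is the methyl-bearing sp2 carbon of the C18=C19 alkene of the head. The tail is traced back to (S)-citronellyl bromide, the head to menaquinone-4 by a cut at C16–C17.
- Enabling feature: C19 is an alkene carbon, so it can be an alkenyllithium that binds the boron carrying C20. The borate-substituted C18=C19 alkene is then the most electron-rich of seven, so I2 triggers a 1,2-shift of C20 from boron to C19 and B/I elimination. Two nucleophilic carbons are joined oxidatively (Zweifel olefination).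
- Forward order: tail (steps 1–5) and head (steps 6–10) are made in parallel, joined in step 11, and the quinone is released in step 12. No ring is formed; the naphthalene comes with menaquinone-4.
- Stereochemistry: C27 (R) comes from (S)-citronellyl bromide. The C2, C6 and C10 alkenes are bought E. C14 is E from SeO2 oxidation of the E-methyl, C22 is E from syn-methylalumination, and C18 is E from the Z iodide by the stereoinvertive key step.

Key step: step 11

Assumption: menaquinone-4 (all-E), (S)-citronellyl bromide, 1-(trimethylsilyl)propyne and N-ethylidene-tert-butylamine are taken as catalogue chemicals; the (S) bromide maps onto the (27R) centre because only the CIP ranking of the two chain arms changes, not the spatial arrangement.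

**Route**

Step 1
Reactants: 1 (S)-citronellyl bromide; 2 1-(trimethylsilyl)propyne
Product: 3 [(6R)-6,10-dimethylundec-9-en-1-yn-1-yl]trimethylsilane
Conditions: 2, n-BuLi, THF, −78 → −20 °C; then 1, DMPU, −78 °C → rt
Reagents that add atoms: none
Why: Propargylic lithiation of the silyl propyne and SN2 alkylation by the primary bromide (three-carbon alkyne homologation) should give the acetylene, the silyl group disfavouring the allene, and the stereocentre two carbons from the reacting CH2 is not involved.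

Step 2
Reactants: 3 [(6R)-6,10-dimethylundec-9-en-1-yn-1-yl]trimethylsilane
Product: 4 (6R)-6,10-dimethylundec-9-en-1-yne
Conditions: K2CO3, MeOH, rt
Reagents that add atoms: none
Why: Methoxide-mediated protodesilylation cleaves only the C(sp)–Si bond and leaves the alkene and the stereocentre untouched.

Step 3
Reactants: 4 (6R)-6,10-dimethylundec-9-en-1-yne
Product: 7 (3E,8R)-4,8,12-trimethyltrideca-3,11-dien-1-ol, via alkenyldimethylalane 5 (not isolated), via lithium alkenylalanate 6 (not isolated)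
Conditions: Me3Al, Cp2ZrCl2 (cat.), CH2Cl2, 0 °C → rt; volatiles removed; n-BuLi, THF/hexane, −78 → 0 °C; oxirane, 0 °C → rt; aqueous work-up
Reagents that add atoms: trimethylaluminium, C[Al](C)C; oxirane, C1CO1
Why: Zirconium-catalysed methylalumination (Negishi carboalumination) adds methyl and aluminium syn across the terminal alkyne with aluminium on the terminal carbon while the trisubstituted alkene is inert, and the derived alanate opens oxirane with retention at the alkenyl carbon, so the new alkene is E.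

Step 4
Reactants: 7 (3E,8R)-4,8,12-trimethyltrideca-3,11-dien-1-ol
Product: 8 (3E,8R)-1-iodo-4,8,12-trimethyltrideca-3,11-diene
Conditions: I2, PPh3, imidazole, CH2Cl2, 0 °C → rt
Reagents that add atoms: iodine, II
Why: Appel-type iodination displaces the alkoxyphosphonium ion of the primary alcohol by SN2 and does not touch the alkenes.

Step 5
Reactants: 8 (3E,8R)-1-iodo-4,8,12-trimethyltrideca-3,11-diene
Product: 10 4,4,5,5-tetramethyl-2-[(3E,8R)-4,8,12-trimethyltrideca-3,11-dien-1-yl]-1,3,2-dioxaborolane, via homoallyllithium 9 (not isolated)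
Conditions: t-BuLi (2 equiv), Et2O/pentane, −78 °C; then 2-isopropoxy-4,4,5,5-tetramethyl-1,3,2-dioxaborolane, −78 °C → rt; H2O
Reagents that add atoms: 2-isopropoxy-4,4,5,5-tetramethyl-1,3,2-dioxaborolane, CC(C)OB1OC(C)(C)C(C)(C)O1
Why: Lithium–iodine exchange of the primary iodide followed by electrophilic borylation is a polar sequence, chosen because a homoallyl radical could scramble the alkene geometry through a cyclopropylcarbinyl radical, so the E alkene should survive.

Step 6
Reactants: 11 menaquinone-4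
Product: 13 1,4-dimethoxy-2-methyl-3-[(2E,6E,10E)-3,7,11,15-tetramethylhexadeca-2,6,10,14-tetraen-1-yl]naphthalene, via menaquinol-4 12 (not isolated)
Conditions: Na2S2O4, Bu4NBr (cat.), THF/H2O, rt, argon; then aq. KOH, Me2SO4, rt
Reagents that add atoms: dimethyl sulfate, COS(=O)(=O)OC
Why: Reductive methylation: dithionite reduces the quinone and the hydroquinone dianion is O-methylated under phase-transfer conditions, the basic medium avoiding acid-catalysed chromanol formation.

Step 7
Reactants: 13 1,4-dimethoxy-2-methyl-3-[(2E,6E,10E)-3,7,11,15-tetramethylhexadeca-2,6,10,14-tetraen-1-yl]naphthalene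
Product: 14 (2E,6E,10E,14E)-16-(1,4-dimethoxy-3-methylnaphthalen-2-yl)-2,6,10,14-tetramethylhexadeca-2,6,10,14-tetraen-1-ol
Conditions: SeO2 (cat.), t-BuOOH, salicylic acid (cat.), CH2Cl2, 0 °C → rt, stopped at partial conversion
Reagents that add atoms: selenium dioxide, O=[Se]=O (delivers the oxygen atom, catalytic); tert-butyl hydroperoxide, CC(C)(C)OO (terminal source of that oxygen)
Why: SeO2/t-BuOOH allylic oxidation (ene reaction, then [2,3]-sigmatropic shift) should attack the most accessible terminal isopropylidene group and oxidise its E-methyl, giving the (E)-allylic alcohol.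

Step 8
Reactants: 14 (2E,6E,10E,14E)-16-(1,4-dimethoxy-3-methylnaphthalen-2-yl)-2,6,10,14-tetramethylhexadeca-2,6,10,14-tetraen-1-ol
Product: 15 2-[(2E,6E,10E,14E)-16-bromo-3,7,11,15-tetramethylhexadeca-2,6,10,14-tetraen-1-yl]-1,4-dimethoxy-3-methylnaphthalene
Conditions: CBr4, PPh3, CH2Cl2, −20 → 0 °C
Reagents that add atoms: tetrabromomethane, BrC(Br)(Br)Br
Why: Appel bromination under neutral conditions gives the primary allylic bromide by SN2 without allylic transposition or loss of alkene geometry.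

Step 9
Reactants: 15 2-[(2E,6E,10E,14E)-16-bromo-3,7,11,15-tetramethylhexadeca-2,6,10,14-tetraen-1-yl]-1,4-dimethoxy-3-methylnaphthalene
Product: 17 (4E,8E,12E,16E)-18-(1,4-dimethoxy-3-methylnaphthalen-2-yl)-4,8,12,16-tetramethyloctadeca-4,8,12,16-tetraenal, via N-tert-butyl aldimine 16 (not isolated)
Conditions: N-ethylidene-tert-butylamine, LiN(i-Pr)2, THF, −78 → 0 °C; then 15, −78 °C → rt; aq. oxalic acid, rt
Reagents that add atoms: N-ethylidene-tert-butylamine, CC=NC(C)(C)C; water, O
Why: Aza-enolate (metalloenamine) alkylation: the lithiated acetaldimine attacks the primary allylic bromide by SN2 and mild acid hydrolysis releases the aldehyde two carbons longer.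

Step 10
Reactants: 17 (4E,8E,12E,16E)-18-(1,4-dimethoxy-3-methylnaphthalen-2-yl)-4,8,12,16-tetramethyloctadeca-4,8,12,16-tetraenal
Product: 18 2-[(2E,6E,10E,14E,18Z)-19-iodo-3,7,11,15-tetramethylicosa-2,6,10,14,18-pentaen-1-yl]-1,4-dimethoxy-3-methylnaphthalene
Conditions: EtPPh3I, n-BuLi, THF, 0 °C → rt; I2, −78 °C; NaN(SiMe3)2, −20 °C; then 17, −78 → −20 °C
Reagents that add atoms: ethyltriphenylphosphonium iodide, CC[P+](c1ccccc1)(c1ccccc1)c1ccccc1.[I-]; iodine, II
Why: Stork–Zhao-type Wittig olefination with the alpha-iodo ylide Ph3P=C(I)CH3 is kinetically Z-selective for unbranched aldehydes and should place iodine cis to the chain.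

Step 11
Reactants: 18 2-[(2E,6E,10E,14E,18Z)-19-iodo-3,7,11,15-tetramethylicosa-2,6,10,14,18-pentaen-1-yl]-1,4-dimethoxy-3-methylnaphthalene; 10 4,4,5,5-tetramethyl-2-[(3E,8R)-4,8,12-trimethyltrideca-3,11-dien-1-yl]-1,3,2-dioxaborolane
Product: 22 1,4-dimethoxy-2-methyl-3-[(2E,6E,10E,14E,18E,22E,27R)-3,7,11,15,19,23,27,31-octamethyldotriaconta-2,6,10,14,18,22,30-heptaen-1-yl]naphthalene, via alkenyllithium 19 (not isolated), via lithium boronate complex 20 (not isolated), via beta-iodoalkyl boronic ester 21 (not isolated)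
Conditions: 18, t-BuLi (2 equiv), Et2O/THF, −78 °C; 10, −78 → 0 °C; I2, THF/MeOH, −78 °C; NaOMe, MeOH, −78 °C → rt; aq. Na2S2O3
Reagents that add atoms: none
Why: Lithium–iodine exchange on 18 with retention gives alkenyllithium 19, whose C19 adds to the boron of 10 to give borate 20; I2 then attacks the C18=C19 alkene of 20, the C20 CH2 shifts from boron to C19 anti to the breaking C–I bond (1,2-metallate rearrangement) to give 21, and methoxide-induced anti elimination of boron and iodine delivers the alkene. This is the Zweifel olefination in its alkenyllithium/boronic ester form, a transition-metal-free oxidative union of two carbon nucleophiles. No ring is closed. No stereocentre is left by the event, since the two sp3 centres of 21 are destroyed again and both faces of attack converge, and the remote C27 centre is untouched. The geometry of the new C18=C19 alkene is controlled by the Z geometry of 18, because anti migration followed by anti elimination inverts it stereospecifically to E. The step needs iodine to pick one of seven alkenes and only the alkyl group to migrate: the negative charge on boron makes the borate-substituted alkene by far the most nucleophilic at −78 °C, and the pinacol oxygens do not migrate.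

Step 12
Reactants: 22 1,4-dimethoxy-2-methyl-3-[(2E,6E,10E,14E,18E,22E,27R)-3,7,11,15,19,23,27,31-octamethyldotriaconta-2,6,10,14,18,22,30-heptaen-1-yl]naphthalene
Product: 23 2-methyl-3-[(2E,6E,10E,14E,18E,22E,27R)-3,7,11,15,19,23,27,31-octamethyldotriaconta-2,6,10,14,18,22,30-heptaen-1-yl]naphthalene-1,4-dione
Conditions: (NH4)2Ce(NO3)6, MeCN/H2O/CH2Cl2, 0 °C
Reagents that add atoms: water, O
Why: Oxidative demethylation of the 1,4-dimethoxyarene by tetravalent cerium (two one-electron oxidations, water adds and methanol leaves) should regenerate the quinone faster than the isolated trisubstituted alkenes react.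

**Compound list**

1 | (S)-citronellyl bromide, (6S)-8-bromo-2,6-dimethyloct-2-ene | CC(C)=CCC[C@H](C)CCBr | starting material
2 | 1-(trimethylsilyl)propyne | CC#C[Si](C)(C)C | starting material
3 | [(6R)-6,10-dimethylundec-9-en-1-yn-1-yl]trimethylsilane | CC(C)=CCC[C@H](C)CCCC#C[Si](C)(C)C | intermediate
4 | (6R)-6,10-dimethylundec-9-en-1-yne | CC(C)=CCC[C@H](C)CCCC#C | intermediate
5 | dimethyl[(1E,6R)-2,6,10-trimethylundeca-1,9-dien-1-yl]alane (formed in the flask) | CC(C)=CCC[C@H](C)CCC/C(C)=C/[Al](C)C | intermediate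
6 | lithium butyl(dimethyl)[(1E,6R)-2,6,10-trimethylundeca-1,9-dien-1-yl]aluminate (formed in the flask) | [Li+].CC(C)=CCC[C@H](C)CCC/C(C)=C/[Al-](C)(C)CCCC | intermediate
7 | (3E,8R)-4,8,12-trimethyltrideca-3,11-dien-1-ol | CC(C)=CCC[C@H](C)CCC/C(C)=C/CCO | intermediate
8 | (3E,8R)-1-iodo-4,8,12-trimethyltrideca-3,11-diene | CC(C)=CCC[C@H](C)CCC/C(C)=C/CCI | intermediate
9 | [(3E,8R)-4,8,12-trimethyltrideca-3,11-dien-1-yl]lithium (formed in the flask) | CC(C)=CCC[C@H](C)CCC/C(C)=C/CC[Li] | intermediate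
10 | 4,4,5,5-tetramethyl-2-[(3E,8R)-4,8,12-trimethyltrideca-3,11-dien-1-yl]-1,3,2-dioxaborolane | CC(C)=CCC[C@H](C)CCC/C(C)=C/CCB1OC(C)(C)C(C)(C)O1 | intermediate
11 | menaquinone-4, 2-methyl-3-[(2E,6E,10E)-3,7,11,15-tetramethylhexadeca-2,6,10,14-tetraen-1-yl]naphthalene-1,4-dione | CC(C)=CCC/C(C)=C/CC/C(C)=C/CC/C(C)=C/CC1=C(C)C(=O)c2ccccc2C1=O | starting material
12 | menaquinol-4, the 1,4-dihydroxynaphthalene of 11 (formed in the flask) | CC(C)=CCC/C(C)=C/CC/C(C)=C/CC/C(C)=C/Cc1c(C)c(O)c2ccccc2c1O | intermediate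
13 | 1,4-dimethoxy-2-methyl-3-[(2E,6E,10E)-3,7,11,15-tetramethylhexadeca-2,6,10,14-tetraen-1-yl]naphthalene | CC(C)=CCC/C(C)=C/CC/C(C)=C/CC/C(C)=C/Cc1c(C)c(OC)c2ccccc2c1OC | intermediate
14 | (2E,6E,10E,14E)-16-(1,4-dimethoxy-3-methylnaphthalen-2-yl)-2,6,10,14-tetramethylhexadeca-2,6,10,14-tetraen-1-ol | OC/C(C)=C/CC/C(C)=C/CC/C(C)=C/CC/C(C)=C/Cc1c(C)c(OC)c2ccccc2c1OC | intermediate
15 | 2-[(2E,6E,10E,14E)-16-bromo-3,7,11,15-tetramethylhexadeca-2,6,10,14-tetraen-1-yl]-1,4-dimethoxy-3-methylnaphthalene | BrC/C(C)=C/CC/C(C)=C/CC/C(C)=C/CC/C(C)=C/Cc1c(C)c(OC)c2ccccc2c1OC | intermediate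
16 | N-tert-butyl imine of aldehyde 17 (formed in the flask) | CC(C)(C)/N=C/CC/C(C)=C/CC/C(C)=C/CC/C(C)=C/CC/C(C)=C/Cc1c(C)c(OC)c2ccccc2c1OC | intermediate
17 | (4E,8E,12E,16E)-18-(1,4-dimethoxy-3-methylnaphthalen-2-yl)-4,8,12,16-tetramethyloctadeca-4,8,12,16-tetraenal | O=CCC/C(C)=C/CC/C(C)=C/CC/C(C)=C/CC/C(C)=C/Cc1c(C)c(OC)c2ccccc2c1OC | intermediate
18 | 2-[(2E,6E,10E,14E,18Z)-19-iodo-3,7,11,15-tetramethylicosa-2,6,10,14,18-pentaen-1-yl]-1,4-dimethoxy-3-methylnaphthalene (iodine cis to the chain) | I/C(C)=C\CC/C(C)=C/CC/C(C)=C/CC/C(C)=C/CC/C(C)=C/Cc1c(C)c(OC)c2ccccc2c1OC | intermediate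
19 | alkenyllithium from 18, lithium in place of iodine with the geometry kept (formed in the flask) | [Li]/C(C)=C\CC/C(C)=C/CC/C(C)=C/CC/C(C)=C/CC/C(C)=C/Cc1c(C)c(OC)c2ccccc2c1OC | intermediate
20 | lithium boronate complex: pinacolato boron carrying the C16 alkyl group of 10 and the alkenyl group of 19, boron cis to the chain (formed in the flask) | [Li+].CC(C)=CCC[C@H](C)CCC/C(C)=C/CC[B-]1(OC(C)(C)C(C)(C)O1)/C(C)=C\CC/C(C)=C/CC/C(C)=C/CC/C(C)=C/CC/C(C)=C/Cc1c(C)c(OC)c2ccccc2c1OC | intermediate
21 | beta-iodoalkyl boronic ester: C19 carries Bpin, methyl and the migrated C20, C18 carries iodine anti to C20; one of two face diastereomers drawn, the other has both new centres inverted (formed in the flask) | CC(C)=CCC[C@H](C)CCC/C(C)=C/CC[C@](C)(B1OC(C)(C)C(C)(C)O1)[C@H](I)CC/C(C)=C/CC/C(C)=C/CC/C(C)=C/CC/C(C)=C/Cc1c(C)c(OC)c2ccccc2c1OC | intermediate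
22 | 1,4-dimethoxy-2-methyl-3-[(2E,6E,10E,14E,18E,22E,27R)-3,7,11,15,19,23,27,31-octamethyldotriaconta-2,6,10,14,18,22,30-heptaen-1-yl]naphthalene | CC(C)=CCC[C@H](C)CCC/C(C)=C/CC/C(C)=C/CC/C(C)=C/CC/C(C)=C/CC/C(C)=C/CC/C(C)=C/Cc1c(C)c(OC)c2ccccc2c1OC | intermediate
23 | 2-methyl-3-[(2E,6E,10E,14E,18E,22E,27R)-3,7,11,15,19,23,27,31-octamethyldotriaconta-2,6,10,14,18,22,30-heptaen-1-yl]naphthalene-1,4-dione (CNP0319612.1) | CC(C)=CCC[C@H](C)CCC/C(C)=C/CC/C(C)=C/CC/C(C)=C/CC/C(C)=C/CC/C(C)=C/CC/C(C)=C/CC1=C(C)C(=O)c2ccccc2C1=O | target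

**Count and risks**

Total steps: 12. Longest linear sequence: 7 steps (steps 6–12 from menaquinone-4; equally steps 1–5, 11, 12 from (S)-citronellyl bromide).

Most likely to fail:

1. Step 11. The hindered alkenyllithium may be captured incompletely by the boronic ester. Iodine may add to, or iodo-methoxylate, other alkenes. Partial syn elimination would erode the E geometry. The fallback replaces the stereoinvertive boronate rearrangement by a stereoretentive palladium-catalysed Negishi sp3–sp2 coupling, which needs the E iodide. It sets out from bromide 15 and from organolithium 9 (made from 8 as in step 5) and comes back at 22. Bromide 15 is alkylated with lithiated 2 (n-BuLi, THF, −78 °C) to give the silyl enyne F1. MeLi·LiBr in THF cleaves the C–Si bond to the lithium acetylide F2, which is methylated in the same flask (MeI, DMPU) to the 2-alkyne F3. Hydrozirconation with excess Cp2Zr(H)Cl (THF, 50 °C, to settle zirconium on the methyl-bearing carbon) gives the alkenylzirconocene chloride F4, and I2 converts it with retention into the (18E)-alkenyl iodide F5. Organolithium 9 is transmetalated with ZnCl2 to the alkylzinc chloride F6. Coupling of F5 with F6 under Pd(dppf)Cl2 catalysis (THF, rt), through oxidative addition to zerovalent palladium with retention, should give 22.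

2. Step 7. Site selectivity among four trisubstituted alkenes may be poor, the alcohol may over-oxidise to the enal, and conversion may stall. The fallback rebuilds the terminal unit instead of oxidising it in place; it sets out from 13 and comes back at 14. Terminal-selective bromohydrin formation (NBS, THF/H2O, 0 °C) gives the bromohydrin F7. K2CO3 in MeOH closes it to the terminal epoxide F8. H5IO6 (Et2O/THF) cleaves the epoxide to the trisnor aldehyde F9. E-selective Wittig olefination with ethyl 2-(triphenylphosphoranylidene)propanoate (CH2Cl2, rt) gives the enoate F10. i-Bu2AlH (CH2Cl2, −78 °C) reduces it to 14.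

3. Step 10. Halogen scrambling of the iodo ylide may lower conversion, and Z selectivity may erode. The fallback makes the cis-halo alkene by selective cross-coupling instead of olefination; it sets out from 17 and comes back at alkenyllithium 19 within step 11. Dibromo-olefination of 17 (CBr4, PPh3, CH2Cl2, 0 °C) gives the 1,1-dibromoalkene F11. Trans-selective monomethylation (Me2Zn, Pd(DPEphos)Cl2 cat., THF; zerovalent palladium inserts into the less hindered C–Br bond trans to the chain) gives the (Z)-2-bromo-2-alkene F12, with bromine cis to the chain. Bromine–lithium exchange (t-BuLi, 2 equiv, −78 °C) then gives 19 with retention.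

**Further compounds**

F1 | step 11 | [(5E,9E,13E,17E)-19-(1,4-dimethoxy-3-methylnaphthalen-2-yl)-5,9,13,17-tetramethylnonadeca-5,9,13,17-tetraen-1-yn-1-yl]trimethylsilane | C[Si](C)(C)C#CCC/C(C)=C/CC/C(C)=C/CC/C(C)=C/CC/C(C)=C/Cc1c(C)c(OC)c2ccccc2c1OC
F2 | step 11 | lithium acetylide of F1 (lithium in place of silicon) | [Li]C#CCC/C(C)=C/CC/C(C)=C/CC/C(C)=C/CC/C(C)=C/Cc1c(C)c(OC)c2ccccc2c1OC
F3 | step 11 | 1,4-dimethoxy-2-methyl-3-[(2E,6E,10E,14E)-3,7,11,15-tetramethylicosa-2,6,10,14-tetraen-18-yn-1-yl]naphthalene | CC#CCC/C(C)=C/CC/C(C)=C/CC/C(C)=C/CC/C(C)=C/Cc1c(C)c(OC)c2ccccc2c1OC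
F4 | step 11 | chlorobis(cyclopentadienyl)alkenylzirconium from F3, zirconium on C19 and trans to the chain | Cl[Zr](C1C=CC=C1)(C1C=CC=C1)/C(C)=C/CC/C(C)=C/CC/C(C)=C/CC/C(C)=C/CC/C(C)=C/Cc1c(C)c(OC)c2ccccc2c1OC
F5 | step 11 | 2-[(2E,6E,10E,14E,18E)-19-iodo-3,7,11,15-tetramethylicosa-2,6,10,14,18-pentaen-1-yl]-1,4-dimethoxy-3-methylnaphthalene | I/C(C)=C/CC/C(C)=C/CC/C(C)=C/CC/C(C)=C/CC/C(C)=C/Cc1c(C)c(OC)c2ccccc2c1OC
F6 | step 11 | chloro[(3E,8R)-4,8,12-trimethyltrideca-3,11-dien-1-yl]zinc | CC(C)=CCC[C@H](C)CCC/C(C)=C/CC[Zn]Cl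
F7 | step 7 | (6E,10E,14E)-3-bromo-16-(1,4-dimethoxy-3-methylnaphthalen-2-yl)-2,6,10,14-tetramethylhexadeca-6,10,14-trien-2-ol (racemic at C3) | CC(C)(O)C(Br)CC/C(C)=C/CC/C(C)=C/CC/C(C)=C/Cc1c(C)c(OC)c2ccccc2c1OC
F8 | step 7 | terminal 14,15-epoxide of 13 (racemic) | CC1(C)OC1CC/C(C)=C/CC/C(C)=C/CC/C(C)=C/Cc1c(C)c(OC)c2ccccc2c1OC
F9 | step 7 | (4E,8E,12E)-14-(1,4-dimethoxy-3-methylnaphthalen-2-yl)-4,8,12-trimethyltetradeca-4,8,12-trienal | O=CCC/C(C)=C/CC/C(C)=C/CC/C(C)=C/Cc1c(C)c(OC)c2ccccc2c1OC
F10 | step 7 | ethyl (2E,6E,10E,14E)-16-(1,4-dimethoxy-3-methylnaphthalen-2-yl)-2,6,10,14-tetramethylhexadeca-2,6,10,14-tetraenoate | CCOC(=O)/C(C)=C/CC/C(C)=C/CC/C(C)=C/CC/C(C)=C/Cc1c(C)c(OC)c2ccccc2c1OC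
F11 | step 10 | 2-[(2E,6E,10E,14E)-19,19-dibromo-3,7,11,15-tetramethylnonadeca-2,6,10,14,18-pentaen-1-yl]-1,4-dimethoxy-3-methylnaphthalene | BrC(Br)=CCC/C(C)=C/CC/C(C)=C/CC/C(C)=C/CC/C(C)=C/Cc1c(C)c(OC)c2ccccc2c1OC
F12 | step 10 | 2-[(2E,6E,10E,14E,18Z)-19-bromo-3,7,11,15-tetramethylicosa-2,6,10,14,18-pentaen-1-yl]-1,4-dimethoxy-3-methylnaphthalene | Br/C(C)=C\CC/C(C)=C/CC/C(C)=C/CC/C(C)=C/CC/C(C)=C/Cc1c(C)c(OC)c2ccccc2c1OC
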